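**Plan**

1. Retrosynthesis: the three aryl O–H and two aryl C–CHO groups go back to O‑methyl ethers and aryl C–H. The C4–C5 and C9'–C10' bonds are then cut together, followed by C4–CH3 and C9'–aryl of a (Z)-styrene, and last the C4=C5 bond of α‑gurjunene is restored (its C4 methyl carbon becomes C9').
2. Forward: the seven‑membered ring is taken intact from α‑gurjunene (ozonolysis, cyclopropane hydration). The C1 side chain is grown to alkyne, aryl alkyne and (Z)-styrene, and the C5 ketone becomes the C5=C6 enol triflate.
3. One palladium domino step then closes the cyclopentane and joins the isobutenyl unit; hydrogenation, double formylation and deprotection finish the arene.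
4. Stereochemistry: C1, C7 and C10 come unchanged from α‑gurjunene. C4 is set in the ring closure by allylic strain at C1. C9' follows from the Z alkene, syn carbopalladation and retentive coupling.
5. Enabling feature: quaternary C4 is bonded both to C5 of the C5=C6 alkene in the seven‑membered ring and to the benzylic C9'. A C5 vinylpalladium adding across C4=C9' therefore builds the five‑membered ring C1–C2–C3–C4–C5 and leaves palladium on C9' with no β‑hydrogen, ready for coupling to C10'.

Key step: step 9

Remark on locants: guaiane numbering is used (ring carbons C1–C10, C11 the carbinol carbon, C14 the methyl on C10, C15 the methyl on C4); C9' is the benzylic carbon, C10' and C11' the next side‑chain carbons.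
Assumption: commercial (−)-α‑gurjunene has the configuration of the SMILES of 1, and hydroxy ketone 8 reacts in its open form and not as the cyclic hemiketal.

**Step 1**
Reactants: 1 (−)-α‑gurjunene
Product: 3 4,8,8-trimethyl-3-(3-oxobutyl)bicyclo[5.1.0]octan-2-one, via ozonide 2 (not isolated)
Conditions: O3, CH2Cl2, −78 °C; Me2S, −78 °C → rt
Reagents that add atoms: ozone, [O-][O+]=O
Why: Ozonolysis (Criegee mechanism) cleaves the only C=C bond of 1, the tetrasubstituted C4=C5 bond, and reductive work‑up of ozonide 2 should release the methyl ketone (C4) and the ring ketone (C5) without touching C1, C6, C7 or C10.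

**Step 2**
Reactants: 3 seco‑diketone
Product: 7 3-(but-3-yn-1-yl)-4,8,8-trimethylbicyclo[5.1.0]octan-2-one, via lithium enolate 4 (not isolated), via enol phosphate 5 (not isolated), via lithium acetylide 6 (not isolated)
Conditions: LiN(i-Pr)2 (1.05 equiv), THF, −78 °C; ClP(O)(OEt)2, −78 → 0 °C; LiN(i-Pr)2 (2.2 equiv), −78 → −20 °C; aq. NH4Cl, cold
Reagents that add atoms: diethyl chlorophosphate, CCOP(=O)(Cl)OCC (its atoms sit in intermediate 5 only and leave again as diethyl phosphate)
Why: Kinetic deprotonation of the methyl group, O‑phosphorylation and base‑induced elimination of the enol phosphate is the standard one‑flask conversion of a methyl ketone into a terminal alkyne; the ring ketone should stay out because its only α‑hydrogen is the hindered C1 methine (C6 is a cyclopropane carbon), and low temperature with a cold quench should guard C1 against epimerisation.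

**Step 3**
Reactants: 7 alkynyl cyclopropyl ketone
Product: 8 (2R,3R,6R)-2-(but-3-yn-1-yl)-6-(2-hydroxypropan-2-yl)-3-methylcycloheptan-1-one
Conditions: 2 M aq. H2SO4, THF, 0 °C → rt
Reagents that add atoms: water, O
Why: Acid‑promoted hydrolytic opening of a gem‑dimethylcyclopropyl ketone (homoconjugate hydration, as in the classical carone series): the C6–C11 bond, aligned with the carbonyl π system, ionises to the tertiary C11 cation that water traps, so C6 becomes the α‑methylene and C7 keeps its configuration.

**Step 4**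
Reactants: 8 hydroxy ketone
Product: 9 (2R,3R,6R)-2-(but-3-yn-1-yl)-3-methyl-6-[2-(triethylsilyloxy)propan-2-yl]cycloheptan-1-one
Conditions: Et3SiOTf, 2,6-lutidine, CH2Cl2, −78 → 0 °C
Reagents that add atoms: triethylsilyl triflate, CC[Si](CC)(CC)OS(=O)(=O)C(F)(F)F
Why: Silylation of a tertiary alcohol with a silyl triflate and a hindered pyridine base is fast at low temperature, where the ketone is not converted into a silyl enol ether and the terminal alkyne is inert.

**Step 5**
Reactants: 9 silyl ether alkyne; 10 2-iodo-1,3,5-trimethoxybenzene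
Product: 11 (2R,3R,6R)-3-methyl-6-[2-(triethylsilyloxy)propan-2-yl]-2-[4-(2,4,6-trimethoxyphenyl)but-3-yn-1-yl]cycloheptan-1-one
Conditions: Pd(PPh3)2Cl2 (5 mol%), CuI (10 mol%), Et3N, DMF, 60 °C
Reagents that add atoms: none
Why: Sonogashira coupling of a terminal alkyne with an aryl iodide tolerates the ketone and the silyl ether, and the iodide is reactive enough despite its two ortho methoxy groups.

**Step 6**
Reactants: 11 aryl alkyne
Product: 12 (Z)-alkenyl pinacol boronate (Bpin on C4 and H on C9'; aryl cis to the C3 chain)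
Conditions: CuCl (10 mol%), Xantphos (10 mol%), NaOt-Bu (20 mol%), B2pin2, MeOH, THF, rt
Reagents that add atoms: bis(pinacolato)diboron, CC1(C)OB(OC1(C)C)B1OC(C)(C)C(C)(C)O1
Why: Copper‑catalysed borylcupration/protonation (formal syn hydroboration): the Cu–Bpin species adds syn with copper on the aryl‑bearing C9' and boron on C4, as is general for aryl alkyl alkynes, and methanol replaces copper by hydrogen with retention, which fixes the aryl group cis to the C3 chain while the hindered ketone should be left alone.

**Step 7**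
Reactants: 12 alkenyl boronate
Product: 13 (2R,3R,6R)-3-methyl-2-[(3Z)-3-methyl-4-(2,4,6-trimethoxyphenyl)but-3-en-1-yl]-6-[2-(triethylsilyloxy)propan-2-yl]cycloheptan-1-one
Conditions: MeI, Pd2(dba)3 (2.5 mol%), P(o-tol)3, K2CO3, DMF/H2O, 60 °C
Reagents that add atoms: iodomethane, CI
Why: Suzuki–Miyaura coupling of an alkenylboronate with iodomethane proceeds with retention of alkene geometry, so the new methyl group (C15) takes the place of boron trans to the aryl group and the (Z)-styrene results.

**Step 8**
Reactants: 13 (Z)-styrene ketone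
Product: 15 (3R,6R,7R)-6-methyl-7-[(3Z)-3-methyl-4-(2,4,6-trimethoxyphenyl)but-3-en-1-yl]-3-[2-(triethylsilyloxy)propan-2-yl]cyclohept-1-en-1-yl triflate, via potassium enolate 14 (not isolated)
Conditions: KN(SiMe3)2, THF, −78 °C; PhNTf2, −78 → 0 °C
Reagents that add atoms: N‑phenylbis(trifluoromethanesulfonimide), O=S(=O)(N(c1ccccc1)S(=O)(=O)C(F)(F)F)C(F)(F)F
Why: Kinetic enolate formation and O‑triflation: the bulky amide base removes a hydrogen from the C6 methylene faster than the C1 methine at −78 °C, and trapping with PhNTf2 fixes the C5=C6 enol triflate while C1 is never enolised and the acid‑sensitive styrene sees only base.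

**Step 9**
Reactants: 15 enol triflate; 16 2-methylprop-1-enylboronic acid pinacol ester
Product: 19 (1R,4R,7R,10R)-4-[(1R)-3-methyl-1-(2,4,6-trimethoxyphenyl)but-2-en-1-yl]-11-(triethylsilyloxy)guai-5-ene core, via vinylpalladium triflate 17 (not isolated), via benzylpalladium triflate 18 (not isolated)
Conditions: Pd(PPh3)4 (10 mol%), Cs2CO3, 1,4-dioxane/H2O (10:1), 80 °C, 16 added over 2 h
Reagents that add atoms: none
Why: Zerovalent palladium inserts into the C5–OTf bond to give the cationic vinylpalladium 17 (divalent palladium), which adds syn across the tethered C4=C9' bond to give benzylpalladium 18, held as an η3‑benzyl species with no β‑hydrogen (C4 is quaternary, the other neighbour is the aryl ipso carbon); base‑assisted transmetalation with 16 and reductive elimination then form C9'–C10' with retention, a domino intramolecular Heck carbopalladation/Suzuki–Miyaura capture of the kind known for alkylpalladium intermediates that cannot eliminate. The cyclopentane C1–C2–C3–C4–C5 closes in the 5‑exo‑trig mode, attack at the disubstituted alkene carbon C4 being preferred over 6‑endo attack at the aryl‑bearing C9'. C4 is controlled by the ring stereocentre C1: allylic 1,2‑strain with the palladium at C5 turns the C2–C3 tether pseudoaxial, so the alkene reaches the C5–Pd bond from that face only, which places the C4 methyl cis to C10 and C9' cis to H1. C9' is controlled relative to C4 by the Z geometry of the styrene together with syn addition and retentive coupling. The step needs ring closure to outrun direct coupling of 17 with 16; closure is intramolecular and fast on the triflate‑derived cationic complex, and slow addition of 16 keeps transmetalation behind it.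

**Step 10**
Reactants: 19 bicyclic diene
Product: 20 (1R,4R,7R,10R)-4-[(1R)-3-methyl-1-(2,4,6-trimethoxyphenyl)butyl]-11-(triethylsilyloxy)guai-5-ene core
Conditions: H2 (1 atm), Pt/C (5%), EtOAc, rt, stopped after one equivalent
Reagents that add atoms: none
Why: Heterogeneous catalytic hydrogenation should saturate the exposed isobutenyl C10'=C11' bond in preference to the C5=C6 bond, which is shielded by quaternary C4 on one side and the silyloxyisopropyl group at C7 on the other, and platinum is chosen to limit double‑bond migration; no stereocentre is formed.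

**Step 11**
Reactants: 20 trimethoxyarene
Product: 21 3',5'-dibromo derivative of 20 (3,5-dibromo-2,4,6-trimethoxyphenyl group)
Conditions: NBS (2.05 equiv), MeCN, 0 °C
Reagents that add atoms: N‑bromosuccinimide, O=C1CCC(=O)N1Br
Why: Electrophilic aromatic bromination: the two free ring positions, each flanked by two methoxy groups, react with NBS far faster than the hindered trisubstituted alkene.

**Step 12**
Reactants: 21 dibromide
Product: 24 3',5'-diformyl derivative of 20 (3,5-diformyl-2,4,6-trimethoxyphenyl group), via aryldilithium 22 (not isolated), via bis(lithium aminoalkoxide) 23 (not isolated)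
Conditions: t-BuLi (4.4 equiv), THF, −78 °C; DMF, −78 → 0 °C; aq. NH4Cl
Reagents that add atoms: N,N‑dimethylformamide, CN(C)C=O
Why: Double bromine–lithium exchange followed by formylation with DMF (Bouveault‑type aldehyde synthesis): each aryllithium is stabilised by its two ortho methoxy groups, and the tetrahedral adducts 23 release the aldehydes only on aqueous work‑up, so no acid reaches the silyl ether or the alkene.

**Step 13**
Reactants: 24 silyl ether dialdehyde
Product: 25 tri‑O‑methyl ether of the target (free C11 tertiary alcohol)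
Conditions: Bu4NF, THF, 0 °C → rt
Reagents that add atoms: none
Why: Fluoride‑induced cleavage of the tertiary triethylsilyl ether (Si–F bond formation) leaves the non‑enolisable aldehydes, the alkene and the aryl methyl ethers untouched.

**Step 14**
Reactants: 25 trimethyl ether
Product: 27 target, 5-{(1R)-1-[(1R,3aR,4R,7R)-7-(2-hydroxypropan-2-yl)-1,4-dimethyl-1,2,3,3a,4,5,6,7-octahydroazulen-1-yl]-3-methylbutyl}-2,4,6-trihydroxybenzene-1,3-dicarbaldehyde, via trilithium phenoxide 26 (not isolated)
Conditions: 4-MeC6H4SLi (from 4-MeC6H4SH, n-BuLi; excess), HMPA/toluene, 110 °C; aq. HCl work‑up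
Reagents that add atoms: none
Why: Nucleophilic (SN2) O‑demethylation by an aryl thiolate: all three methoxy groups are ortho or para to a formyl group, so each phenoxide is a good leaving group, and the basic medium spares the tertiary alcohol and the alkene that acidic demethylating agents would ionise.

**Compound list**

1 | (−)-α‑gurjunene | CC1=C2[C@H]3[C@H](C3(C)C)CC[C@@H](C)[C@H]2CC1 | starting material
2 | secondary ozonide of 1 (1,2,4‑trioxolane across C4 and C5; either orientation of the peroxide bridge) | CC12CC[C@@H]3[C@H](C)CC[C@@H]4[C@@H](C4(C)C)C3(OO1)O2 | intermediate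
3 | 4,8,8-trimethyl-3-(3-oxobutyl)bicyclo[5.1.0]octan-2-one (C1/C6/C7/C10 of 1 unchanged) | CC(=O)CC[C@@H]1[C@H](C)CC[C@@H]2[C@H](C1=O)C2(C)C | intermediate
4 | lithium enolate of the methyl ketone of 3 (terminal) | [Li+].[O-]C(=C)CC[C@@H]1[C@H](C)CC[C@@H]2[C@H](C1=O)C2(C)C | intermediate
5 | diethyl enol phosphate of the methyl ketone of 3 | CCOP(=O)(OCC)OC(=C)CC[C@@H]1[C@H](C)CC[C@@H]2[C@H](C1=O)C2(C)C | intermediate
6 | lithium acetylide of 7 | [Li+].[C-]#CCC[C@@H]1[C@H](C)CC[C@@H]2[C@H](C1=O)C2(C)C | intermediate
7 | 3-(but-3-yn-1-yl)-4,8,8-trimethylbicyclo[5.1.0]octan-2-one (C1/C6/C7/C10 of 1 unchanged) | C#CCC[C@@H]1[C@H](C)CC[C@@H]2[C@H](C1=O)C2(C)C | intermediate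
8 | (2R,3R,6R)-2-(but-3-yn-1-yl)-6-(2-hydroxypropan-2-yl)-3-methylcycloheptan-1-one | C#CCC[C@@H]1[C@H](C)CC[C@@H](C(C)(C)O)CC1=O | intermediate
9 | triethylsilyl ether of 8 | C#CCC[C@@H]1[C@H](C)CC[C@@H](C(C)(C)O[Si](CC)(CC)CC)CC1=O | intermediate
10 | 2-iodo-1,3,5-trimethoxybenzene | COc1cc(OC)c(I)c(OC)c1 | starting material
11 | aryl alkyne ketone (2,4,6-trimethoxyphenyl on the alkyne terminus) | COc1cc(OC)c(C#CCC[C@@H]2[C@H](C)CC[C@@H](C(C)(C)O[Si](CC)(CC)CC)CC2=O)c(OC)c1 | intermediate
12 | (Z)-alkenyl pinacol boronate (Bpin on C4; aryl cis to the C3 chain) | COc1cc(OC)c(/C=C(/B3OC(C)(C)C(C)(C)O3)CC[C@@H]2[C@H](C)CC[C@@H](C(C)(C)O[Si](CC)(CC)CC)CC2=O)c(OC)c1 | intermediate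
13 | (Z)-styrene ketone (methyl on C4 trans to aryl) | COc1cc(OC)c(/C=C(/C)CC[C@@H]2[C@H](C)CC[C@@H](C(C)(C)O[Si](CC)(CC)CC)CC2=O)c(OC)c1 | intermediate
14 | potassium C5=C6 enolate of 13 | COc1cc(OC)c(/C=C(/C)CC[C@@H]2[C@H](C)CC[C@@H](C(C)(C)O[Si](CC)(CC)CC)C=C2[O-])c(OC)c1.[K+] | intermediate
15 | (3R,6R,7R)-cyclohept-1-en-1-yl triflate with tethered (Z)-styrene | COc1cc(OC)c(/C=C(/C)CC[C@@H]2[C@H](C)CC[C@@H](C(C)(C)O[Si](CC)(CC)CC)C=C2OS(=O)(=O)C(F)(F)F)c(OC)c1 | intermediate
16 | 2-methylprop-1-enylboronic acid pinacol ester | CC(C)=CB1OC(C)(C)C(C)(C)O1 | starting material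
17 | C5 vinylpalladium bis(triphenylphosphine) triflate (divalent palladium) | COc1cc(OC)c(/C=C(/C)CC[C@@H]2[C@H](C)CC[C@@H](C(C)(C)O[Si](CC)(CC)CC)C=C2[Pd-]([P+](c3ccccc3)(c3ccccc3)c3ccccc3)[P+](c3ccccc3)(c3ccccc3)c3ccccc3)c(OC)c1.[O-]S(=O)(=O)C(F)(F)F | intermediate
18 | cyclised C9' benzylpalladium bis(triphenylphosphine) triflate (drawn σ‑bound; η3‑benzyl in the flask) | c1ccc(cc1)[P+](c1ccccc1)(c1ccccc1)[Pd-]([P+](c1ccccc1)(c1ccccc1)c1ccccc1)[C@@H](c1c(OC)cc(OC)cc1OC)[C@@]1(C)CC[C@H]2C1=C[C@H](C(C)(C)O[Si](CC)(CC)CC)CC[C@H]2C.[O-]S(=O)(=O)C(F)(F)F | intermediate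
19 | (1R,4R,7R,10R,9'R) bicyclic core with 10',11'-ene side chain, trimethoxyphenyl group and C11 triethylsilyl ether | CC(C)=C[C@@H](c1c(OC)cc(OC)cc1OC)[C@@]1(C)CC[C@H]2C1=C[C@H](C(C)(C)O[Si](CC)(CC)CC)CC[C@H]2C | intermediate
20 | side‑chain saturated analogue of 19 (isobutyl on C9') | CC(C)C[C@@H](c1c(OC)cc(OC)cc1OC)[C@@]1(C)CC[C@H]2C1=C[C@H](C(C)(C)O[Si](CC)(CC)CC)CC[C@H]2C | intermediate
21 | 3',5'-dibromo derivative of 20 | CC(C)C[C@@H](c1c(OC)c(Br)c(OC)c(Br)c1OC)[C@@]1(C)CC[C@H]2C1=C[C@H](C(C)(C)O[Si](CC)(CC)CC)CC[C@H]2C | intermediate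
22 | 3',5'-dilithio derivative of 20 | CC(C)C[C@@H](c1c(OC)c([Li])c(OC)c([Li])c1OC)[C@@]1(C)CC[C@H]2C1=C[C@H](C(C)(C)O[Si](CC)(CC)CC)CC[C@H]2C | intermediate
23 | bis(lithium dimethylamino alkoxide) adduct of 22 with DMF (aminal carbons undefined) | CC(C)C[C@@H](c1c(OC)c(C(O[Li])N(C)C)c(OC)c(C(O[Li])N(C)C)c1OC)[C@@]1(C)CC[C@H]2C1=C[C@H](C(C)(C)O[Si](CC)(CC)CC)CC[C@H]2C | intermediate
24 | 3',5'-diformyl derivative of 20 | CC(C)C[C@@H](c1c(OC)c(C=O)c(OC)c(C=O)c1OC)[C@@]1(C)CC[C@H]2C1=C[C@H](C(C)(C)O[Si](CC)(CC)CC)CC[C@H]2C | intermediate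
25 | tri‑O‑methyl ether of the target | CC(C)C[C@@H](c1c(OC)c(C=O)c(OC)c(C=O)c1OC)[C@@]1(C)CC[C@H]2C1=C[C@H](C(C)(C)O)CC[C@H]2C | intermediate
26 | trilithium triphenoxide of the target | CC(C)C[C@@H](c1c(O[Li])c(C=O)c(O[Li])c(C=O)c1O[Li])[C@@]1(C)CC[C@H]2C1=C[C@H](C(C)(C)O)CC[C@H]2C | intermediate
27 | CNP0281883.1, (1R,4R,7R,10R,9'R) in guaiane numbering | CC(C)C[C@@H](c1c(O)c(C=O)c(O)c(C=O)c1O)[C@@]1(C)CC[C@H]2C1=C[C@H](C(C)(C)O)CC[C@H]2C | target

**Totals and risks**

Total step count: 14. Longest linear sequence: 14 steps, from 1 to 27; 10 and 16 are purchased.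

The three steps most likely to fail:

Step 9. The vinylpalladium may couple with the boronate before it cyclises. The hindered benzylpalladium may transmetalate so slowly that it decays, for example by closing onto the C5=C6 bond. The tether may also deliver the alkene from both faces. The fallback separates ring closure from the C9'–C10' bond. It sets out from 15, which under Pd(PPh3)4, B2pin2 and KOAc in 1,4‑dioxane at 80 °C should undergo Heck cyclisation terminated by Miyaura borylation to give the C9' benzylic pinacol boronate F1. Zweifel olefination then follows: 2-methylprop-1-enyllithium (from 1-bromo-2-methylprop-1-ene and t-BuLi) adds to boron, and I2 with NaOMe induces 1,2‑migration of C9' with retention and elimination, giving the isobutenyl compound. The fallback comes back to the route at 19.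

Step 6. The two ortho methoxy groups may erode the regioselectivity of the boryl–copper addition, and the alkoxide medium may slowly epimerise C1 next to the ketone. The fallback sets out from 11 and uses hydrozirconation, where the large zirconocene goes to the less hindered C4. Cp2Zr(H)Cl (3 equiv, THF, rt) should reduce the ketone and add H–Zr syn across the alkyne, and I2 then gives the (E)-iodoalkene C5 alcohol F2 as a mixture at C5. Negishi coupling with MeZnCl and Pd(PPh3)4 gives the (Z)-styrene C5 alcohol F3, and Dess–Martin periodinane oxidation comes back to the route at 13.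

Step 10. Both alkenes are trisubstituted and hindered, so hydrogen uptake may not stop cleanly at the side chain, or the ring double bond may migrate on the metal surface. The fallback sets out from 15 and changes the coupling partner so that the alkene to be reduced is 1,1‑disubstituted. The conditions of step 9 with 2-methylallylboronic acid pinacol ester should give the 11',12'-ene isomer F4. Diimide (2-nitrobenzenesulfonohydrazide, Et3N, CH2Cl2, rt) reduces only this terminal alkene, and the fallback comes back to the route at 20.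

**Further compounds**

F1 | step 9 | C9' benzylic pinacol boronate of the cyclised core (Bpin in place of the isobutenyl group) | CC1(C)OB(OC1(C)C)[C@@H](c1c(OC)cc(OC)cc1OC)[C@@]1(C)CC[C@H]2C1=C[C@H](C(C)(C)O[Si](CC)(CC)CC)CC[C@H]2C
F2 | step 6 | (E)-iodoalkene C5 alcohol (iodine on C4; mixture at C5) | COc1cc(OC)c(/C=C(/I)CC[C@@H]2[C@H](C)CC[C@@H](C(C)(C)O[Si](CC)(CC)CC)CC2O)c(OC)c1
F3 | step 6 | (Z)-styrene C5 alcohol (mixture at C5) | COc1cc(OC)c(/C=C(/C)CC[C@@H]2[C@H](C)CC[C@@H](C(C)(C)O[Si](CC)(CC)CC)CC2O)c(OC)c1
F4 | step 10 | 11',12'-ene isomer of 19 (2-methylallyl group on C9') | C=C(C)C[C@@H](c1c(OC)cc(OC)cc1OC)[C@@]1(C)CC[C@H]2C1=C[C@H](C(C)(C)O[Si](CC)(CC)CC)CC[C@H]2C
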